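Its constants were drawn at random within sensible limits; the result is computed.

The ratio I watch is the time a flask needs to pass its charge through step 1, divided by the time it is given.

    starting material ⇌ tight pair (K1 = 0.0050, k1 = 0.041 s⁻¹, Ea1 = 103 kJ mol⁻¹, ΔH1 = −32.0 kJ mol⁻¹)
    tight pair ⇌ loose pair (K2 = 0.41, k2 = 14 s⁻¹, Ea2 = 92.0 kJ mol⁻¹, ΔH2 = −33.0 kJ mol⁻¹)
    partner + tight pair → target (k3 = 240 L mol⁻¹ s⁻¹, Ea3 = 60.0 kJ mol⁻¹)
    partner + loose pair → isomer of the product A (k4 = 140 L mol⁻¹ s⁻¹, Ea4 = 64.0 kJ mol⁻¹)
    target ⇌ isomer of the product B (K5 = 2.9, k5 = 5.5 × 10⁻⁴ s⁻¹, Ea5 = 126 kJ mol⁻¹, ΔH5 = 41.0 kJ mol⁻¹)
    solid substrate ⇌ starting material, rate k6*(cs6 - [starting material]) while solid is left; crystals form when [starting material] > cs6 (cs6 = 43 mM, k6 = 0.011 s⁻¹)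
    partner + protic impurity → quenched reagent (k7 = 3.8 L mol⁻¹ s⁻¹, Ea7 = 46.0 kJ mol⁻¹)
    (constants at 110 °C)

in all of them: solid substrate 0.11 M; partner 0.440 M; protic impurity 0.0330 M; time 30 min
- violet: temperature 110 °C
- grey: temperature 90 °C
- amber: temperature 70 °C

- as a solid, counted per litre of solution: solid substrate
- all constants are for 110 °C and move with temperature by the activation energies and enthalpies
- at the start none of the solid substrate is in solution
- what has only dissolved of solid substrate counts as not reacted

1. which flask leads in amount of target, in percent of the solid substrate charged ("all alike" within 1.5 percentage points) (violet / grey / amber / all alike)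
2. how much target is there at the end, in percent of the solid substrate charged: violet
3. how much target is there at the end, in percent of the solid substrate charged: grey
4. how much target is there at the end, in percent of the solid substrate charged: amber

**First guess.** Amber is the hard flask, so I start there. Arrhenius factors between the same two temperatures are powers of one another, so I divide by 100, the speed-up of step 5, raised to Ea1/Ea5. This takes the forward constant f of step 1 from 0.041 s⁻¹ down to 9.46 × 10⁻⁴ s⁻¹ in amber. Suppose step 1 stands at equilibrium, with 0.0161 as its constant. Even with the impurity and the whole charge taken off the partner, 0.297 M remains, so capture of the tight pair runs at 7.93 s⁻¹. Starting material would then vanish at 0.128 s⁻¹.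

**The objection.** That is faster than f, yet step 1 cannot pass starting material faster than its forward constant. The equilibrium is false in amber: falling back runs at 0.0587 s⁻¹, far slower than capture, so between these two routes nearly all of the tight pair is captured. In amber I therefore take forward step 1 as the rate-limiting step.

**Better estimate.** Let a be the dissolved starting material, d the dissolution coefficient and c the solubility. The pool gains d(c−a) and loses f·a. In amber d is about ten times f, so the pool sits steady at a = dc/(d+f) = 39.6 mM. With S the solid charged, the emptying time, S/(f·a), is 48.9 min, which is longer than the 30 min allowed.

**Two doubts.** The pool must fill first, which takes about 1/(d+f) = 1.40 min, so I reckon that amber passes 58.5% of its charge. Does the solid last that long? The reckoning leaves 5.55% undissolved, so on this estimate the steady drain holds to the end in amber.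

**The other flasks.** The same formula gives violet an emptying time of 4.92 min, well inside its time. But there the target relaxes towards isomer of the product B with a half-life of 15.6 min, shorter than the run. In grey that half-life is 109 min, long against 30 min. Grey, at 90 °C, lies in temperature between 70 °C and 110 °C, so I expect its emptying time to lie between those of amber and violet. I commit to grey, though I have no figure for its target.

**The forecast.** It also names grey, and it does give figures: 44% for violet, 85% for grey and 55% for amber. Its ground is that “90 °C gets near-complete conversion with little isomerisation”.

**The result.** Grey leads with 85.2%, against 43.7% in violet and 55.4% in amber, where conversion ends at 58.2% with 5.84% of the solid still undissolved. Filling time plus the matching part of the emptying time puts 30.0% conversion in amber at 16.1 min, and amber reaches it at 16.1 min. The same sum for violet gives 1.80 min, and violet reaches that conversion at 1.84 min.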